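**Retrosynthetic overview**

1. Feature: atoms C1–C10 form one ten-membered perimeter whose only cross-ring bond is C1–C5. C5 is α to the C6 ketone and C1 is the β-carbon of a C9 ynone, so a single transannular Michael bond makes ring A (cyclopentane C1–C5) and ring B (cycloheptane C1, C5–C10) together and leaves C1 open to a methyl cuprate.
2. Target ⇐ β-face epoxidation of an 8-methyl C8=C9 alkene ⇐ C9 ketone by C8 methylenation and reductive 1,3-transposition; O6 vanillate ⇐ O4-chelation-controlled reduction of the C6 ketone.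
3. trans-Fused hydroazulene-6,9-dione ⇐ ten-membered 6,9-dione with a C1≡C10 alkyne (key step, one flask).
4. Ynedione ⇐ CrCl2–NiCl2 closure of C9–C10 on an iodoalkyne keto aldehyde; both carbonyls come from one ozonolysis of a 1,5-diene.
5. C4 ⇐ Sharpless epoxidation; the 2-isopropylglycidyl tosylate is opened twice (alkenyl Grignard for C5–C6, relay epoxide, silylpropargyl lithium for C3–C2). Ring order: ten-membered ring first, rings A and B together in the key step, oxirane last.

Key step: step 13

Remark: locants C1–C10 are those of the overview; α is the face of the C1 methyl group, O4 and O6, β the face of H5 and the isopropyl group, and the absolute configuration is that of the given SMILES.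

**Step 1**
Reactants: 1 3-methylbutanal
Product: 2 3-methyl-2-methylidenebutanal
Conditions: aq. CH2O, pyrrolidine (10 mol %), propionic acid (10 mol %), i-PrOH, 45 °C
Reagents that add atoms: formaldehyde, C=O
Why: Amine-catalysed Mannich condensation of the α-unbranched aldehyde with formaldehyde and loss of the amine (α-methylenation) should give the 2-substituted acrolein.

**Step 2**
Reactants: 2 3-methyl-2-methylidenebutanal
Product: 3 3-methyl-2-methylidenebutan-1-ol
Conditions: NaBH4, CeCl3·7H2O, MeOH, 0 °C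
Reagents that add atoms: none
Why: Luche reduction attacks the enal carbonyl 1,2 and leaves the 1,1-disubstituted alkene.

**Step 3**
Reactants: 3 3-methyl-2-methylidenebutan-1-ol
Product: 4 [(2S)-2-(propan-2-yl)oxiran-2-yl]methanol
Conditions: Ti(OiPr)4 (5 mol %), L-(+)-diethyl tartrate (6 mol %), t-BuOOH, 4 Å MS, CH2Cl2, −20 °C
Reagents that add atoms: tert-butyl hydroperoxide, CC(C)(C)OO
Why: Sharpless asymmetric epoxidation of a 2-substituted allylic alcohol; with L-(+)-tartrate the titanium complex should deliver oxygen to the face that gives the (S)-epoxy alcohol, which fixes C4 of the target.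

**Step 4**
Reactants: 4 [(2S)-2-(propan-2-yl)oxiran-2-yl]methanol
Product: 5 [(2R)-2-(propan-2-yl)oxiran-2-yl]methyl 4-methylbenzenesulfonate
Conditions: TsCl, Et3N, DMAP (cat.), CH2Cl2, 0 °C
Reagents that add atoms: 4-toluenesulfonyl chloride, Cc1ccc(cc1)S(=O)(=O)Cl
Why: Sulfonylation of the primary alcohol leaves both C4–O bonds untouched, so the configuration is retained (the descriptor changes by priority only).

**Step 5**
Reactants: 6 2,3-dibromoprop-1-ene; 7 allylmagnesium bromide
Product: 8 2-bromohexa-1,5-diene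
Conditions: Et2O, 0 °C to rt
Reagents that add atoms: none
Why: The allyl Grignard reagent displaces the allylic bromide (direct and allylic displacement give the same product) and the vinylic bromide is inert.

**Step 6**
Reactants: 8 2-bromohexa-1,5-diene; 5 [(2R)-2-(propan-2-yl)oxiran-2-yl]methyl 4-methylbenzenesulfonate
Product: 11 (2S)-2-(2-methylidenehex-5-en-1-yl)-2-(propan-2-yl)oxirane, via hexa-1,5-dien-2-ylmagnesium bromide 9 (not isolated), via hydroxy tosylate 10 (not isolated)
Conditions: Mg, THF, reflux; CuI (10 mol %), 5, −30 to 0 °C; sat. aq. NH4Cl; K2CO3, MeOH, rt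
Reagents that add atoms: none
Why: Copper-catalysed Grignard opening occurs at the epoxide CH2 (C5–C6 bond) because the neopentyl tosylate resists direct displacement, and base then closes the tertiary alkoxide onto the tosylate (3-exo-tet), which moves the epoxide to the C3 arm with the C4–O bond intact.

**Step 7**
Reactants: 12 trimethyl(prop-1-yn-1-yl)silane; 11 (2S)-2-(2-methylidenehex-5-en-1-yl)-2-(propan-2-yl)oxirane
Product: 14 (5S)-7-methylidene-5-(propan-2-yl)-1-(trimethylsilyl)undec-10-en-1-yn-5-ol, via lithiated silylpropyne 13 (not isolated)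
Conditions: n-BuLi, THF, −78 to 0 °C; 11, BF3·OEt2, −78 °C
Reagents that add atoms: none
Why: BF3-promoted opening of the 2,2-disubstituted epoxide at its CH2 terminus by the propargylic lithium reagent forms C3–C2 and supplies C2, C1 and C10, with C4 untouched.

**Step 8**
Reactants: 14 (5S)-7-methylidene-5-(propan-2-yl)-1-(trimethylsilyl)undec-10-en-1-yn-5-ol
Product: 15 (5S)-7-methylidene-5-(propan-2-yl)-5-[(triethylsilyl)oxy]-1-(trimethylsilyl)undec-10-en-1-yne
Conditions: Et3SiOTf, 2,6-lutidine, CH2Cl2, −78 to 0 °C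
Reagents that add atoms: triethylsilyl trifluoromethanesulfonate, CC[Si](CC)(CC)OS(=O)(=O)C(F)(F)F
Why: A silyl triflate silylates the hindered tertiary alcohol, and O4 must be masked because the free hydroxyl would add 5-exo-dig to C1 of the later ynone.

**Step 9**
Reactants: 15 (5S)-7-methylidene-5-(propan-2-yl)-5-[(triethylsilyl)oxy]-1-(trimethylsilyl)undec-10-en-1-yne
Product: 17 (6S)-4-oxo-6-(propan-2-yl)-6-[(triethylsilyl)oxy]-10-(trimethylsilyl)dec-9-ynal, via bis-ozonide 16 (not isolated)
Conditions: O3, CH2Cl2, −78 °C (Sudan Red end point); PPh3, −78 °C to rt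
Reagents that add atoms: ozone, [O-][O+]=O
Why: Ozonolysis cleaves both alkenes far faster than the silylalkyne, so one operation should unmask the C6 ketone and the C9 aldehyde.

**Step 10**
Reactants: 17 (6S)-4-oxo-6-(propan-2-yl)-6-[(triethylsilyl)oxy]-10-(trimethylsilyl)dec-9-ynal
Product: 18 (6S)-10-iodo-4-oxo-6-(propan-2-yl)-6-[(triethylsilyl)oxy]dec-9-ynal
Conditions: N-iodosuccinimide, AgNO3 (10 mol %), acetone, rt, dark
Reagents that add atoms: N-iodosuccinimide, O=C1CCC(=O)N1I
Why: Silver-catalysed iododesilylation through the silver acetylide is neutral and should spare the base-sensitive γ-keto aldehyde and the silyl ether.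

**Step 11**
Reactants: 18 (6S)-10-iodo-4-oxo-6-(propan-2-yl)-6-[(triethylsilyl)oxy]dec-9-ynal
Product: 19 (9S)-4-hydroxy-9-(propan-2-yl)-9-[(triethylsilyl)oxy]cyclodec-5-yn-1-one (both carbinol epimers)
Conditions: CrCl2 (6 equiv), NiCl2 (2 mol %), THF, rt, 0.003 M, slow addition
Reagents that add atoms: none
Why: Nozaki–Hiyama–Kishi closure of C9–C10: the alkynylchromium species adds to the aldehyde and not to the ketone, and transannular addition to C6 is excluded because it would form a cycloheptyne.

**Step 12**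
Reactants: 19 (9S)-4-hydroxy-9-(propan-2-yl)-9-[(triethylsilyl)oxy]cyclodec-5-yn-1-one
Product: 20 (9S)-9-(propan-2-yl)-9-[(triethylsilyl)oxy]cyclodec-5-yne-1,4-dione (ketones at C6 and C9, alkyne C1≡C10)
Conditions: Dess–Martin periodinane, NaHCO3, CH2Cl2, 0 °C to rt
Reagents that add atoms: none
Why: Dess–Martin oxidation of the propargylic alcohol converges both C9 epimers on the ynone under non-basic conditions.

**Step 13**
Reactants: 20 (9S)-9-(propan-2-yl)-9-[(triethylsilyl)oxy]cyclodec-5-yne-1,4-dione
Product: 24 (3R,3aR,8aR)-8a-methyl-3-(propan-2-yl)-3-[(triethylsilyl)oxy]octahydroazulene-4,7-dione (trans-fused; 1α-methyl; 4α-silyloxy; 5β-H; ketones at C6 and C9), via bromomagnesium dienolate 21 (not isolated), via fusion ene-dione 22 (not isolated), via trimethylsilyl enol ether 23 (not isolated)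
Conditions: MgBr2·OEt2 (2 equiv), i-Pr2NEt (1.5 equiv), CH2Cl2 (0.005 M), 0 °C to rt; HCl in Et2O (1.5 equiv), −78 to 0 °C; THF, Me3SiCl, Me2CuLi (5 equiv, from MeLi and CuI), −78 to −40 °C; AcOH, THF–H2O, 0 °C
Reagents that add atoms: lithium dimethylcuprate, [Li+].C[Cu-]C
Why: Proposed new method: reversible magnesium-mediated soft enolisation should let the C5 enolate of the C6 ketone add across the ring to C1 of the magnesium-activated ynone, the adduct (a vinylogous 1,3-diketone) should rest as dienolate 21 until one equivalent of HCl protonates it at the unhindered C10 to give the C5=C1 fusion enone 22, in which C1 is still a β-carbon and takes methyl from Me2CuLi–Me3SiCl to give enol ether 23; the closest known reaction types are base-mediated intramolecular and transannular Michael additions of ketones to enones and ynones and Me2CuLi–Me3SiCl additions to ring-fusion enones that install angular methyl groups, while the one-flask pair on a cyclodecynedione is new. The single bond C5–C1 closes ring A by 5-exo-dig attack and thereby turns the other seven perimeter atoms into ring B (formally 7-endo-dig). C1 is controlled by C4: on the planar enone 22 the cuprate should enter from the α-face, beside the ether oxygen and opposite the branched isopropyl group. C5 is set when 23 is protonolysed: the proton should enter from the β-face, away from the new α-methyl and the α-silyloxy group, which gives the trans fusion with C6 anti to isopropyl. The step needs C5 and not C7 as donor (C7 could reach C1 only by 5-endo-dig closure through the rigid C8–C9–C10≡C1 unit), carbon and not oxygen attack (the alternative is a seven-membered enol ether), no transannular aldol (a C5–C9 bond would require a cycloheptyne), and survival of the β-silyloxy group, which the low enolate concentration of soft enolisation and silyl trapping at −78 °C should secure.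

**Step 14**
Reactants: 24 (3R,3aR,8aR)-8a-methyl-3-(propan-2-yl)-3-[(triethylsilyl)oxy]octahydroazulene-4,7-dione
Product: 25 (3R,3aR,8aR)-3-hydroxy-8a-methyl-3-(propan-2-yl)octahydroazulene-4,7-dione (4α-hydroxy-6,9-dione)
Conditions: HF·pyridine, pyridine, THF, 0 °C to rt
Reagents that add atoms: none
Why: Buffered fluoride cleavage of the Si–O bond avoids a free alkoxide and hence retro-aldol cleavage of the tertiary β-hydroxy ketone.

**Step 15**
Reactants: 25 (3R,3aR,8aR)-3-hydroxy-8a-methyl-3-(propan-2-yl)octahydroazulene-4,7-dione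
Product: 27 trans-fused 4α,6α-dihydroxy-1α-methyl-4β-isopropyl-9-ketone (H5 and H6 both β), via diethylboron chelate 26 (not isolated)
Conditions: Et2BOMe, THF–MeOH (4:1), −78 °C; NaBH4, −78 °C; AcOH, then MeOH co-evaporation
Reagents that add atoms: none
Why: Narasaka–Prasad reduction: the boron chelate between O4 and O6 activates only the C6 ketone and holds O6 syn to O4, so external hydride should enter past H5, antiperiplanar to the C5–C1 bond to the quaternary carbon, giving the 6α-carbinol, while the unchelated C9 ketone should not react with NaBH4 at −78 °C.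

**Step 16**
Reactants: 28 vanillic acid
Product: 30 4-[(tert-butyldimethylsilyl)oxy]-3-methoxybenzoic acid, via bis-silyl derivative 29 (not isolated)
Conditions: t-BuMe2SiCl, imidazole, DMF, rt; AcOH–THF–H2O, rt
Reagents that add atoms: tert-butyldimethylsilyl chloride, CC(C)(C)[Si](C)(C)Cl
Why: Both acidic sites are silylated and the labile silyl ester is then hydrolysed selectively, leaving the aryl silyl ether.

**Step 17**
Reactants: 27 trans-fused 4α,6α-dihydroxy-9-ketone; 30 4-[(tert-butyldimethylsilyl)oxy]-3-methoxybenzoic acid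
Product: 31 6α-O-[4-(tert-butyldimethylsilyloxy)-3-methoxybenzoyl] ester of 27 (4α-OH free, C9 ketone)
Conditions: EDC·HCl, DMAP (1 equiv), CH2Cl2, rt to 35 °C
Reagents that add atoms: none
Why: Steglich esterification acylates only the secondary O6–H (the tertiary O4–H is inert) and also stops O6 from forming a bridged hemiketal with C9.

**Step 18**
Reactants: 31 6α-O-aroyl 4α-hydroxy-9-ketone
Product: 32 8-methylidene-9-ketone (otherwise as 31)
Conditions: paraformaldehyde, N-methylanilinium trifluoroacetate, THF, reflux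
Reagents that add atoms: formaldehyde, C=O
Why: Mannich-type α-methylenation (aminomethylation of the enol, then loss of N-methylaniline) should occur at C8 because C10 is neopentyl, flanked by the quaternary C1.

**Step 19**
Reactants: 32 8-methylidene-9-ketone
Product: 33 8-methylidene-9-ol (both C9 epimers)
Conditions: NaBH4, CeCl3·7H2O, MeOH, −40 °C
Reagents that add atoms: none
Why: Luche reduction gives the allylic alcohol by 1,2-attack and spares the aryl ester; the C9 configuration is irrelevant because C9 becomes sp2 in the next step.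

**Step 20**
Reactants: 33 8-methylidene-9-ol
Product: 36 C8=C9 alkene carrying the C8 methyl group (6α-aroyloxy, 4α-OH), via sulfonylhydrazine adduct 34 (not isolated), via allylic diazene 35 (not isolated)
Conditions: 2-nitrobenzenesulfonylhydrazide, PPh3, diethyl azodicarboxylate, THF, −30 °C; then rt
Reagents that add atoms: none
Why: Mitsunobu displacement by the sulfonylhydrazide, loss of sulfinic acid and retro-ene loss of N2 from the allylic diazene deliver hydrogen to the exocyclic CH2 and move the double bond to C8=C9 regiospecifically (reductive 1,3-transposition).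

**Step 21**
Reactants: 36 C8=C9 alkene
Product: 37 8β,9β-epoxide, O-silylated target (cis-fused oxirane, C8 methyl α)
Conditions: m-CPBA, NaHCO3, CH2Cl2, 0 °C
Reagents that add atoms: 3-chloroperoxybenzoic acid, OOC(=O)c1cccc(Cl)c1
Why: Prilezhaev epoxidation should occur on the β-face because the α-face of C8=C9 is flanked by the axial C1 methyl and the C6 acyloxy group, which sets C8 and C9 together.

**Step 22**
Reactants: 37 8β,9β-epoxide, O-silylated target
Product: 38 target, 6α-vanilloyloxy-4α-hydroxy-8β,9β-epoxide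
Conditions: Bu4NF, AcOH, THF, 0 °C
Reagents that add atoms: none
Why: Fluoride cleaves the aryl silyl ether rapidly, and acetic acid buffering protects the trisubstituted epoxide and the ester.

**Compound list**

1 | 3-methylbutanal | CC(C)CC=O | starting material
2 | 3-methyl-2-methylidenebutanal | CC(C)C(=C)C=O | intermediate
3 | 3-methyl-2-methylidenebutan-1-ol | CC(C)C(=C)CO | intermediate
4 | [(2S)-2-(propan-2-yl)oxiran-2-yl]methanol | CC(C)[C@]1(CO)CO1 | intermediate
5 | [(2R)-2-(propan-2-yl)oxiran-2-yl]methyl 4-methylbenzenesulfonate | CC(C)[C@]1(COS(=O)(=O)c2ccc(C)cc2)CO1 | intermediate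
6 | 2,3-dibromoprop-1-ene | C=C(Br)CBr | starting material
7 | allylmagnesium bromide | C=CC[Mg]Br | starting material
8 | 2-bromohexa-1,5-diene | C=C(Br)CCC=C | intermediate
9 | hexa-1,5-dien-2-ylmagnesium bromide | C=C([Mg]Br)CCC=C | intermediate (not isolated)
10 | (2S)-2-hydroxy-4-methylidene-2-(propan-2-yl)oct-7-en-1-yl 4-methylbenzenesulfonate | CC(C)[C@](O)(COS(=O)(=O)c1ccc(C)cc1)CC(=C)CCC=C | intermediate (not isolated)
11 | (2S)-2-(2-methylidenehex-5-en-1-yl)-2-(propan-2-yl)oxirane | CC(C)[C@]1(CO1)CC(=C)CCC=C | intermediate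
12 | trimethyl(prop-1-yn-1-yl)silane | CC#C[Si](C)(C)C | starting material
13 | [3-(trimethylsilyl)prop-2-yn-1-yl]lithium | [Li]CC#C[Si](C)(C)C | intermediate (not isolated)
14 | (5S)-7-methylidene-5-(propan-2-yl)-1-(trimethylsilyl)undec-10-en-1-yn-5-ol | CC(C)[C@](O)(CCC#C[Si](C)(C)C)CC(=C)CCC=C | intermediate
15 | (5S)-7-methylidene-5-(propan-2-yl)-5-[(triethylsilyl)oxy]-1-(trimethylsilyl)undec-10-en-1-yne | CC(C)[C@](O[Si](CC)(CC)CC)(CCC#C[Si](C)(C)C)CC(=C)CCC=C | intermediate
16 | bis-ozonide of 15 (1,2,4-trioxolanes at both former alkenes) | CC(C)[C@](O[Si](CC)(CC)CC)(CCC#C[Si](C)(C)C)CC1(CCC2OCOO2)OCOO1 | intermediate (not isolated)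
17 | (6S)-4-oxo-6-(propan-2-yl)-6-[(triethylsilyl)oxy]-10-(trimethylsilyl)dec-9-ynal | CC(C)[C@](O[Si](CC)(CC)CC)(CCC#C[Si](C)(C)C)CC(=O)CCC=O | intermediate
18 | (6S)-10-iodo-4-oxo-6-(propan-2-yl)-6-[(triethylsilyl)oxy]dec-9-ynal | CC(C)[C@](O[Si](CC)(CC)CC)(CCC#CI)CC(=O)CCC=O | intermediate
19 | (9S)-4-hydroxy-9-(propan-2-yl)-9-[(triethylsilyl)oxy]cyclodec-5-yn-1-one (carbinol epimers) | CC(C)[C@]1(O[Si](CC)(CC)CC)CCC#CC(O)CCC(=O)C1 | intermediate
20 | (9S)-9-(propan-2-yl)-9-[(triethylsilyl)oxy]cyclodec-5-yne-1,4-dione | CC(C)[C@]1(O[Si](CC)(CC)CC)CCC#CC(=O)CCC(=O)C1 | intermediate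
21 | bromomagnesium dienolate of 22 (O6–Mg, C6=C5–C1=C10–C9=O) | CC(C)[C@]1(O[Si](CC)(CC)CC)CCC2=CC(=O)CCC(O[Mg]Br)=C12 | intermediate (not isolated)
22 | (3R)-3-(propan-2-yl)-3-[(triethylsilyl)oxy]-1,2,3,5,6,8-hexahydroazulene-4,7-dione (C5=C1 fusion enone) | CC(C)[C@]1(O[Si](CC)(CC)CC)CCC2=C1C(=O)CCC(=O)C2 | intermediate (not isolated)
23 | C6 trimethylsilyl enol ether (C5=C6) of 24, 1α-methyl, C9 ketone | C[Si](C)(C)OC1=C2[C@](O[Si](CC)(CC)CC)(C(C)C)CC[C@]2(C)CC(=O)CC1 | intermediate (not isolated)
24 | (3R,3aR,8aR)-8a-methyl-3-(propan-2-yl)-3-[(triethylsilyl)oxy]octahydroazulene-4,7-dione | O=C2CCC(=O)C[C@@]3(C)CC[C@@](O[Si](CC)(CC)CC)(C(C)C)[C@H]23 | intermediate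
25 | (3R,3aR,8aR)-3-hydroxy-8a-methyl-3-(propan-2-yl)octahydroazulene-4,7-dione | O=C2CCC(=O)C[C@@]3(C)CC[C@@](O)(C(C)C)[C@H]23 | intermediate
26 | O4-diethylboryl chelate of 25 | CCB(CC)O[C@@]1(C(C)C)CC[C@]2(C)CC(=O)CCC(=O)[C@@H]12 | intermediate (not isolated)
27 | trans-fused 4α,6α-dihydroxy-1α-methyl-4β-isopropyl-9-ketone | O[C@@H]2CCC(=O)C[C@@]3(C)CC[C@@](O)(C(C)C)[C@H]23 | intermediate
28 | vanillic acid | COc1cc(C(=O)O)ccc1O | starting material
29 | tert-butyldimethylsilyl 4-[(tert-butyldimethylsilyl)oxy]-3-methoxybenzoate | COc1cc(C(=O)O[Si](C)(C)C(C)(C)C)ccc1O[Si](C)(C)C(C)(C)C | intermediate (not isolated)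
30 | 4-[(tert-butyldimethylsilyl)oxy]-3-methoxybenzoic acid | COc1cc(C(=O)O)ccc1O[Si](C)(C)C(C)(C)C | intermediate
31 | 6α-O-[4-(tert-butyldimethylsilyloxy)-3-methoxybenzoyl] 4α-hydroxy-9-ketone | COc1cc(C(=O)O[C@@H]2CCC(=O)C[C@@]3(C)CC[C@@](O)(C(C)C)[C@H]23)ccc1O[Si](C)(C)C(C)(C)C | intermediate
32 | 8-methylidene-9-ketone | COc1cc(C(=O)O[C@@H]2CC(=C)C(=O)C[C@@]3(C)CC[C@@](O)(C(C)C)[C@H]23)ccc1O[Si](C)(C)C(C)(C)C | intermediate
33 | 8-methylidene-9-ol (C9 epimers) | COc1cc(C(=O)O[C@@H]2CC(=C)C(O)C[C@@]3(C)CC[C@@](O)(C(C)C)[C@H]23)ccc1O[Si](C)(C)C(C)(C)C | intermediate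
34 | C9 N-amino-2-nitrobenzenesulfonamide (Mitsunobu adduct) | COc1cc(C(=O)O[C@@H]2CC(=C)C(N(N)S(=O)(=O)c4ccccc4[N+](=O)[O-])C[C@@]3(C)CC[C@@](O)(C(C)C)[C@H]23)ccc1O[Si](C)(C)C(C)(C)C | intermediate (not isolated)
35 | C9 allylic diazene | COc1cc(C(=O)O[C@@H]2CC(=C)C(N=N)C[C@@]3(C)CC[C@@](O)(C(C)C)[C@H]23)ccc1O[Si](C)(C)C(C)(C)C | intermediate (not isolated)
36 | 8-methyl C8=C9 alkene | COc1cc(C(=O)O[C@@H]2CC(C)=CC[C@@]3(C)CC[C@@](O)(C(C)C)[C@H]23)ccc1O[Si](C)(C)C(C)(C)C | intermediate
37 | 8β,9β-epoxide, O-silylated target | COc1cc(C(=O)O[C@@H]2C[C@@]3(C)O[C@H]3C[C@@]3(C)CC[C@@](O)(C(C)C)[C@H]23)ccc1O[Si](C)(C)C(C)(C)C | intermediate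
38 | CNP0254293.2 | COc1cc(C(=O)O[C@@H]2C[C@@]3(C)O[C@H]3C[C@@]3(C)CC[C@@](O)(C(C)C)[C@H]23)ccc1O | target

**Step count and risks**

Total step count: 22. Longest linear sequence: 20 (steps 1–4, 6–15, 17–22); steps 5 and 16 are one-step branches.

Steps most likely to fail:

1. Step 13. The cuprate may deprotonate the doubly activated C10 methylene of 22 and return the dienolate in place of adding, and methyl transfer may occur on the wrong face of C1. The fallback sets out from 20 and comes back at 25. The Michael stage is run alone (MgBr2·OEt2, i-Pr2NEt, then aqueous acid) and ene-dione 22 is isolated. HF·pyridine frees O4 to give the hydroxy ene-dione F1, and (bromomethyl)chlorodimethylsilane with imidazole and DMAP gives the (bromomethyl)dimethylsilyl ether F2. Bu3SnH and AIBN in benzene at 80 °C generate the α-silyl radical, which should add 6-endo to C1, the β-carbon of the enone, from the O4 face and give the bridged siloxane F3 (silicon-tethered radical cyclisation). Bu4NF in DMF at 70 °C then protodesilylates the C–Si bond and frees O4, giving 25 with the C1 methyl cis to O4 by construction.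

2. Step 11. Intermolecular coupling may outrun closure of the strained ten-membered ring. The fallback sets out from 17 and comes back at 20, bypassing steps 10–12. Pinnick oxidation (NaClO2, NaH2PO4, 2-methylbut-2-ene) gives the keto acid F4; K2CO3 in MeOH removes the alkynyl silyl group to give the terminal alkyne acid F5; EtSH, EDC and DMAP give the S-ethyl thioester F6. Slow addition of F6 to PdCl2(dppf), tri(2-furyl)phosphine, CuI and Et3N in DMF at high dilution should close C9–C10 by thioester–alkyne coupling and give ynone 20 directly.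

3. Step 20. The Mitsunobu displacement at the hindered secondary allylic carbinol may stall or divert to elimination. The fallback sets out from 32 and comes back at 36. 4-Toluenesulfonylhydrazide with catalytic AcOH in EtOH gives the C9 tosylhydrazone F7; catecholborane in CHCl3 at 0 °C, then NaOAc·3H2O at reflux, reduces the C=N bond, and the allylic diazene so formed loses N2 with the same 1,3-transposition.

**Further compounds**

F1 | step 13 | (3R)-3-hydroxy-3-(propan-2-yl)-1,2,3,5,6,8-hexahydroazulene-4,7-dione | CC(C)[C@]1(O)CCC2=C1C(=O)CCC(=O)C2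
F2 | step 13 | O4-(bromomethyl)dimethylsilyl ether of F1 | CC(C)[C@]1(O[Si](C)(C)CBr)CCC2=C1C(=O)CCC(=O)C2
F3 | step 13 | bridged siloxane, O4–SiMe2–CH2–C1 on the α-face, 6,9-dione | O=C2CCC(=O)C[C@@]3(C[Si](C)(C)O5)CC[C@@]5(C(C)C)[C@H]23
F4 | step 11 | (6S)-4-oxo-6-(propan-2-yl)-6-[(triethylsilyl)oxy]-10-(trimethylsilyl)dec-9-ynoic acid | CC(C)[C@](O[Si](CC)(CC)CC)(CCC#C[Si](C)(C)C)CC(=O)CCC(=O)O
F5 | step 11 | (6S)-4-oxo-6-(propan-2-yl)-6-[(triethylsilyl)oxy]dec-9-ynoic acid | CC(C)[C@](O[Si](CC)(CC)CC)(CCC#C)CC(=O)CCC(=O)O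
F6 | step 11 | S-ethyl (6S)-4-oxo-6-(propan-2-yl)-6-[(triethylsilyl)oxy]dec-9-ynethioate | CC(C)[C@](O[Si](CC)(CC)CC)(CCC#C)CC(=O)CCC(=O)SCC
F7 | step 20 | C9 4-toluenesulfonylhydrazone of 32 | COc1cc(C(=O)O[C@@H]2CC(=C)C(=NNS(=O)(=O)c4ccc(C)cc4)C[C@@]3(C)CC[C@@](O)(C(C)C)[C@H]23)ccc1O[Si](C)(C)C(C)(C)C
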